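**Retrosynthetic overview**

Numbering used throughout: ring C1 (quaternary; CH3 and C1′H2–O), C2 (CH–CH3), C3, C4, C5 (=CMe2), C6 (CH; side chain C7–C9).
1. Late disconnections: C9 by hydroformylation of a C6 vinyl group, the C1′–OAr ether by Mitsunobu reaction with isofraxidin, and a C3 hydroxyl removed by Barton–McCombie deoxygenation.
2. Key disconnection: C3–C4 and C1–C6 are made together from the acyclic dienol 11 by a thermal oxy-Cope/carbonyl-ene cascade. The cyclohexane is the only ring formed in the route; the coumarin is bought intact.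
3. Enabling feature: the quaternary C1 sits next to the allylic methine C6 (a bond between two allyl termini, hence a Cope retron once C3 is a carbonyl). The exocyclic tetrasubstituted C5=C(CH3)2 alkene with C4H2 beside it is homoallylic to C3 (a carbonyl-ene retron in which an isopropyl group gives up its methine hydrogen).
4. Dienol 11 comes from 2,3-dimethylmaleic anhydride, whose ring fixes the Z alkene that carries the methyl groups of C1 and C2, by reduction, mono-protection, oxidation, asymmetric propargylation, alkyne hydroboration and Suzuki coupling.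

Key step: step 8

Remark on the chemistry: isofraxidin (7-hydroxy-6,8-dimethoxycoumarin) is assumed to be commercially available. The sense of induction in step 4 and the chair assignments in step 8 are derived from models, not from experiment.

**Route**

Step 1
Reactants: 1 2,3-dimethylmaleic anhydride
Product: 2 (2Z)-2,3-dimethylbut-2-ene-1,4-diol
Conditions: LiAlH4 (2.5 equiv), THF, 0 °C → reflux; aqueous NaOH work-up
Reagents that add atoms: none
Why: Hydride reduction of both anhydride carbonyls (LiAlH4 reduction of a cyclic anhydride to the diol); the ring fixes the Z geometry of the tetrasubstituted alkene that later defines C1.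

Step 2
Reactants: 2 (2Z)-2,3-dimethylbut-2-ene-1,4-diol
Product: 3 (2Z)-4-[(4-methoxyphenyl)methoxy]-2,3-dimethylbut-2-en-1-ol
Conditions: NaH (1.0 equiv), THF/DMF, 0 °C; PMBCl (1.0 equiv), Bu4NI (cat.), rt; diol in excess
Reagents that add atoms: 4-methoxybenzyl chloride, COc1ccc(CCl)cc1
Why: Statistical Williamson mono-etherification of a symmetric diol; the PMB ether masks the future aryl-ether oxygen and should survive every step up to its removal with DDQ.

Step 3
Reactants: 3 (2Z)-4-[(4-methoxyphenyl)methoxy]-2,3-dimethylbut-2-en-1-ol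
Product: 4 (2Z)-4-[(4-methoxyphenyl)methoxy]-2,3-dimethylbut-2-enal
Conditions: TEMPO (0.1 equiv), PhI(OAc)2 (1.2 equiv), CH2Cl2, rt
Reagents that add atoms: none
Why: Oxoammonium (TEMPO) oxidation of the primary allylic alcohol stops at the aldehyde and, being non-basic, should not isomerise the Z enal.

Step 4
Reactants: 4 (2Z)-4-[(4-methoxyphenyl)methoxy]-2,3-dimethylbut-2-enal; 5 allenylboronic acid pinacol ester
Product: 6 (4S,5Z)-7-[(4-methoxyphenyl)methoxy]-5,6-dimethylhept-5-en-1-yn-4-ol
Conditions: (S)-3,3′-bis(2,4,6-triisopropylphenyl)-1,1′-binaphthyl-2,2′-diyl hydrogen phosphate [(S)-TRIP, 10 mol%], 4 Å MS, toluene, −20 °C; aqueous work-up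
Reagents that add atoms: none
Why: Chiral phosphoric acid-catalysed propargylboration (SE2′ addition of the allenylboronate through a closed six-membered transition state); the catalyst antipode is chosen to give the 4S carbinol, the only stereocentre carried into the key step.

Step 5
Reactants: 6 (4S,5Z)-7-[(4-methoxyphenyl)methoxy]-5,6-dimethylhept-5-en-1-yn-4-ol
Product: 7 (1E,4S,5Z)-7-[(4-methoxyphenyl)methoxy]-5,6-dimethyl-1-(4,4,5,5-tetramethyl-1,3,2-dioxaborolan-2-yl)hepta-1,5-dien-4-ol
Conditions: B2pin2 (1.1 equiv), CuCl (5 mol%), Xantphos (6 mol%), NaOt-Bu (10 mol%), MeOH (2 equiv), THF, rt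
Reagents that add atoms: bis(pinacolato)diboron, CC1(C)OB(OC1(C)C)B1OC(C)(C)C(C)(C)O1
Why: Copper-boryl syn-addition to the terminal alkyne with boron at the terminal carbon, then protonolysis by MeOH (formal anti-Markovnikov hydroboration), should give the E alkenylboronate without touching the alcohol or the tetrasubstituted alkene.

Step 6
Reactants: 8 3-methylbutan-2-one
Product: 10 3-methylbut-1-en-2-yl trifluoromethanesulfonate, via lithium 3-methylbut-1-en-2-olate 9 (not isolated)
Conditions: LDA (1.05 equiv), THF, −78 °C; PhNTf2 (1.05 equiv), −78 → 0 °C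
Reagents that add atoms: N-phenylbis(trifluoromethanesulfonimide), O=S(=O)(N(c1ccccc1)S(=O)(=O)C(F)(F)F)C(F)(F)F
Why: Kinetic deprotonation at the methyl group by LDA at low temperature and O-sulfonylation of the less substituted enolate (enol triflate formation).

Step 7
Reactants: 7 (1E,4S,5Z)-7-[(4-methoxyphenyl)methoxy]-5,6-dimethyl-1-(4,4,5,5-tetramethyl-1,3,2-dioxaborolan-2-yl)hepta-1,5-dien-4-ol; 10 3-methylbut-1-en-2-yl trifluoromethanesulfonate
Product: 11 (2Z,4S,6E)-1-[(4-methoxyphenyl)methoxy]-2,3,9-trimethyl-8-methylidenedeca-2,6-dien-4-ol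
Conditions: Pd(PPh3)4 (5 mol%), K3PO4 (3 equiv), 1,4-dioxane/H2O, 50 °C
Reagents that add atoms: none
Why: Suzuki–Miyaura alkenyl–alkenyl coupling proceeds with retention at both partners and should deliver the E diene whose terminal C4H2=C5(i-Pr) unit is the ene donor of step 8.

Step 8
Reactants: 11 (2Z,4S,6E)-1-[(4-methoxyphenyl)methoxy]-2,3,9-trimethyl-8-methylidenedeca-2,6-dien-4-ol
Product: 14 (1R,2S,3S,4R)-4-ethenyl-3-{[(4-methoxyphenyl)methoxy]methyl}-2,3-dimethyl-5-(propan-2-ylidene)cyclohexan-1-ol, via oxy-Cope enol 12 (not isolated), via aldehyde 13 (not isolated)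
Conditions: DBU (0.2 equiv), N-methylpyrrolidone (0.02 M, degassed), 205 °C, sealed tube
Reagents that add atoms: none
Why: Proposed new method: heat drives a [3,3] oxy-Cope rearrangement of the 1,5-dien-3-ol through a chair transition state in which C1 of the Z tetrasubstituted alkene bonds to C6 of the E diene, the enol 12 tautomerises (DBU) to aldehyde 13, and the C3 carbonyl then undergoes an intramolecular type 2 carbonyl-ene reaction with the C4H2=C5 alkene, C3–C4 forming while the isopropyl methine hydrogen passes to oxygen so that the C5=C(CH3)2 alkene appears. The closest known reaction type is the thermal tandem oxy-Cope/transannular carbonyl-ene cascade of 1,2-divinylcyclohexanols under base-buffered conditions, together with thermal and Me2AlCl-promoted type 2 ene cyclisations of 6-methylene aldehydes; new here are the acyclic secondary dienol and the isopropyl group as hydrogen donor. The only ring, the cyclohexane, is closed in the ene step in the type 2 mode (6-exo-trig at the carbonyl carbon, both ene carbons C4 and C5 ending inside the ring). C1 and C6 are set in the Cope step by alkene geometry (Z puts CH2OPMB axial on C1, E puts H axial on C6) and their absolute sense by the carbinol centre of 11 (4S; C3 in ring numbering), whose hydroxyl must sit equatorial to avoid a 1,3-diaxial clash with the axial CH2OPMB; C2 is set in the ene step under dynamic control, since the α-centre of 13 epimerises through 12 and the chair ene transition state with equatorial C2 methyl and axial C6 vinyl (no allylic strain against the C5 isopropyl) should be preferred, and the axial C3 carbinol is erased in step 10. The step needs the [3,3] shift to outrun retro-ene fragmentation of the homoallylic alcohol, which the conjugating vinyl substituent on C6 should favour, and hydrogen transfer from the isopropyl methine and not from C6–H, which geometry secures because only the exocyclic hydrogen can reach the carbonyl oxygen in the six-membered ene array.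

Step 9
Reactants: 14 (1R,2S,3S,4R)-4-ethenyl-3-{[(4-methoxyphenyl)methoxy]methyl}-2,3-dimethyl-5-(propan-2-ylidene)cyclohexan-1-ol
Product: 15 O-[(1R,2S,3S,4R)-4-ethenyl-3-{[(4-methoxyphenyl)methoxy]methyl}-2,3-dimethyl-5-(propan-2-ylidene)cyclohexyl] 1H-imidazole-1-carbothioate
Conditions: 1,1′-thiocarbonyldiimidazole (3 equiv), DMAP (0.3 equiv), toluene, 90 °C
Reagents that add atoms: 1,1′-thiocarbonyldiimidazole, S=C(n1ccnc1)n1ccnc1
Why: Thioacylation of the hindered secondary alcohol prepares the C3–O bond for radical cleavage (first half of a Barton–McCombie deoxygenation).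

Step 10
Reactants: 15 O-[(1R,2S,3S,4R)-4-ethenyl-3-{[(4-methoxyphenyl)methoxy]methyl}-2,3-dimethyl-5-(propan-2-ylidene)cyclohexyl] 1H-imidazole-1-carbothioate
Product: 16 1-({[(1R,2R,6R)-2-ethenyl-1,6-dimethyl-3-(propan-2-ylidene)cyclohexyl]methoxy}methyl)-4-methoxybenzene
Conditions: Bu3SnH (3 equiv, 0.2 M), AIBN (0.2 equiv), toluene, 90 °C
Reagents that add atoms: none
Why: Barton–McCombie deoxygenation: the stannyl radical adds to C=S, β-scission gives the secondary C3 radical, and Bu3SnH kept at high concentration should reduce it before it can add across the ring to the vinyl group; C3 is no longer a stereocentre.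

Step 11
Reactants: 16 1-({[(1R,2R,6R)-2-ethenyl-1,6-dimethyl-3-(propan-2-ylidene)cyclohexyl]methoxy}methyl)-4-methoxybenzene
Product: 17 [(1R,2R,6R)-2-ethenyl-1,6-dimethyl-3-(propan-2-ylidene)cyclohexyl]methanol
Conditions: DDQ (1.3 equiv), CH2Cl2/pH 7 buffer (10:1), 0 °C
Reagents that add atoms: none
Why: Oxidative cleavage of the electron-rich PMB ether by DDQ (hydride abstraction, then hydrolysis of the oxocarbenium ion) frees the neopentyl alcohol; short contact at 0 °C should spare the isolated alkenes.

Step 12
Reactants: 17 [(1R,2R,6R)-2-ethenyl-1,6-dimethyl-3-(propan-2-ylidene)cyclohexyl]methanol; 18 isofraxidin (7-hydroxy-6,8-dimethoxy-2H-chromen-2-one)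
Product: 19 7-{[(1R,2R,6R)-2-ethenyl-1,6-dimethyl-3-(propan-2-ylidene)cyclohexyl]methoxy}-6,8-dimethoxy-2H-chromen-2-one
Conditions: PPh3 (2.5 equiv), DIAD (2.5 equiv), toluene (high concentration), sonication, 25–40 °C
Reagents that add atoms: none
Why: Mitsunobu etherification: isofraxidin is acidic enough to protonate the betaine and its phenoxide displaces the oxyphosphonium group at the primary neopentyl CH2, a slow SN2 that high concentration and sonication are meant to drive; no stereocentre is involved.

Step 13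
Reactants: 19 7-{[(1R,2R,6R)-2-ethenyl-1,6-dimethyl-3-(propan-2-ylidene)cyclohexyl]methoxy}-6,8-dimethoxy-2H-chromen-2-one
Product: 20 3-[(1R,2R,3R)-2-{[(6,8-dimethoxy-2-oxo-2H-chromen-7-yl)oxy]methyl}-2,3-dimethyl-6-(propan-2-ylidene)cyclohexyl]propanal
Conditions: Rh(acac)(CO)2 (2 mol%), Xantphos (4 mol%), CO/H2 (1:1, 20 bar), toluene, 70 °C
Reagents that add atoms: carbon monoxide, [C-]#[O+]
Why: Rhodium-catalysed hydroformylation with the wide-bite-angle ligand Xantphos should add H and CHO anti-Markovnikov to the monosubstituted alkene only; the tetrasubstituted alkene and the coumarin double bond are expected to be inert.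

Step 14
Reactants: 20 3-[(1R,2R,3R)-2-{[(6,8-dimethoxy-2-oxo-2H-chromen-7-yl)oxy]methyl}-2,3-dimethyl-6-(propan-2-ylidene)cyclohexyl]propanal
Product: 21 7-{[(1R,2R,6R)-2-(3-hydroxypropyl)-1,6-dimethyl-3-(propan-2-ylidene)cyclohexyl]methoxy}-6,8-dimethoxy-2H-chromen-2-one
Conditions: NaBH4 (1 equiv), MeOH/THF, −20 °C
Reagents that add atoms: none
Why: Chemoselective borohydride reduction of the aliphatic aldehyde at low temperature; the coumarin lactone should be reduced far more slowly.

**Compound list**

1 | 2,3-dimethylmaleic anhydride | CC1=C(C)C(=O)OC1=O | starting material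
2 | (2Z)-2,3-dimethylbut-2-ene-1,4-diol | OC/C(C)=C(C)\CO | intermediate
3 | (2Z)-4-[(4-methoxyphenyl)methoxy]-2,3-dimethylbut-2-en-1-ol | COc1ccc(COC/C(C)=C(C)\CO)cc1 | intermediate
4 | (2Z)-4-[(4-methoxyphenyl)methoxy]-2,3-dimethylbut-2-enal | COc1ccc(COC/C(C)=C(C)\C=O)cc1 | intermediate
5 | allenylboronic acid pinacol ester | C=C=CB1OC(C)(C)C(C)(C)O1 | starting material
6 | (4S,5Z)-7-[(4-methoxyphenyl)methoxy]-5,6-dimethylhept-5-en-1-yn-4-ol | COc1ccc(COC/C(C)=C(C)\[C@@H](O)CC#C)cc1 | intermediate
7 | (1E,4S,5Z)-7-[(4-methoxyphenyl)methoxy]-5,6-dimethyl-1-(4,4,5,5-tetramethyl-1,3,2-dioxaborolan-2-yl)hepta-1,5-dien-4-ol | COc1ccc(COC/C(C)=C(C)\[C@@H](O)C/C=C/B2OC(C)(C)C(C)(C)O2)cc1 | intermediate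
8 | 3-methylbutan-2-one | CC(=O)C(C)C | starting material
9 | lithium 3-methylbut-1-en-2-olate | [Li+].[O-]C(=C)C(C)C | intermediate
10 | 3-methylbut-1-en-2-yl trifluoromethanesulfonate | C=C(OS(=O)(=O)C(F)(F)F)C(C)C | intermediate
11 | (2Z,4S,6E)-1-[(4-methoxyphenyl)methoxy]-2,3,9-trimethyl-8-methylidenedeca-2,6-dien-4-ol | COc1ccc(COC/C(C)=C(C)\[C@@H](O)C/C=C/C(=C)C(C)C)cc1 | intermediate
12 | (1E,3S,4R)-4-ethenyl-3-{[(4-methoxyphenyl)methoxy]methyl}-2,3,6-trimethyl-5-methylidenehept-1-en-1-ol (oxy-Cope enol) | COc1ccc(COC[C@](C)(/C(C)=C/O)[C@H](C=C)C(=C)C(C)C)cc1 | intermediate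
13 | (2S,3S,4R)-4-ethenyl-3-{[(4-methoxyphenyl)methoxy]methyl}-2,3,6-trimethyl-5-methylideneheptanal (productive C2 epimer; the other epimer interconverts through 12) | COc1ccc(COC[C@](C)([C@H](C)C=O)[C@H](C=C)C(=C)C(C)C)cc1 | intermediate
14 | (1R,2S,3S,4R)-4-ethenyl-3-{[(4-methoxyphenyl)methoxy]methyl}-2,3-dimethyl-5-(propan-2-ylidene)cyclohexan-1-ol | COc1ccc(COC[C@]2(C)[C@H](C)[C@H](O)CC(=C(C)C)[C@H]2C=C)cc1 | intermediate
15 | O-[(1R,2S,3S,4R)-4-ethenyl-3-{[(4-methoxyphenyl)methoxy]methyl}-2,3-dimethyl-5-(propan-2-ylidene)cyclohexyl] 1H-imidazole-1-carbothioate | COc1ccc(COC[C@]2(C)[C@H](C)[C@H](OC(=S)n3ccnc3)CC(=C(C)C)[C@H]2C=C)cc1 | intermediate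
16 | 1-({[(1R,2R,6R)-2-ethenyl-1,6-dimethyl-3-(propan-2-ylidene)cyclohexyl]methoxy}methyl)-4-methoxybenzene | COc1ccc(COC[C@]2(C)[C@H](C)CCC(=C(C)C)[C@H]2C=C)cc1 | intermediate
17 | [(1R,2R,6R)-2-ethenyl-1,6-dimethyl-3-(propan-2-ylidene)cyclohexyl]methanol | OC[C@]1(C)[C@H](C)CCC(=C(C)C)[C@H]1C=C | intermediate
18 | isofraxidin (7-hydroxy-6,8-dimethoxy-2H-chromen-2-one) | COc1cc2ccc(=O)oc2c(OC)c1O | starting material
19 | 7-{[(1R,2R,6R)-2-ethenyl-1,6-dimethyl-3-(propan-2-ylidene)cyclohexyl]methoxy}-6,8-dimethoxy-2H-chromen-2-one | COc1cc2ccc(=O)oc2c(OC)c1OC[C@]1(C)[C@H](C)CCC(=C(C)C)[C@H]1C=C | intermediate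
20 | 3-[(1R,2R,3R)-2-{[(6,8-dimethoxy-2-oxo-2H-chromen-7-yl)oxy]methyl}-2,3-dimethyl-6-(propan-2-ylidene)cyclohexyl]propanal | COc1cc2ccc(=O)oc2c(OC)c1OC[C@]1(C)[C@H](C)CCC(=C(C)C)[C@H]1CCC=O | intermediate
21 | 7-{[(1R,2R,6R)-2-(3-hydroxypropyl)-1,6-dimethyl-3-(propan-2-ylidene)cyclohexyl]methoxy}-6,8-dimethoxy-2H-chromen-2-one | COc1cc2ccc(=O)oc2c(OC)c1OC[C@]1(C)[C@H](C)CCC(=C(C)C)[C@H]1CCCO | target

**Step count**

Total step count: 14. Longest linear sequence: 13 steps (steps 1–5 and 7–14; step 6 is a one-step side branch).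

**Steps most likely to fail**

Step 8 (Proposed new method). What may go wrong: at 205 °C retro-ene fragmentation of the homoallylic alcohol may outrun the [3,3] shift, a boat transition state may erode the C1/C6 relationship, or the ene step may take hydrogen unselectively. The fallback uses known chemistry in two separate stages, sets out from 11 and comes back at 14. Compound 11 is deprotonated with KH and 18-crown-6 in THF (0 °C → rt) to the potassium alkoxide F1, which should undergo the anionic oxy-Cope rearrangement to the potassium enolate F2. Protonation with AcOH at −78 °C gives aldehyde 13, now isolated and equilibrated at its α-centre with DBU. Me2AlCl in CH2Cl2 (−78 → 0 °C) then promotes the type 2 carbonyl-ene closure to 14.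

Step 12. What may go wrong: displacement at the neopentyl carbon by the di-ortho-substituted phenoxide may be so slow that the betaine is consumed by side reactions and the alcohol is recovered. The fallback sets out from 17 and comes back at 19. Alcohol 17 is converted with Tf2O and 2,6-lutidine (CH2Cl2, −78 °C) into the neopentyl triflate F3. Isofraxidin 18 is deprotonated with Cs2CO3 in DMF to the caesium phenoxide F4, which displaces the triflate (25–50 °C) in a Williamson-type alkylation to give 19.

Step 4. What may go wrong: poor facial discrimination by the catalyst on a fully substituted, hindered enal, or a slow reaction that lets the uncatalysed racemic addition compete. The fallback sets out from 4 and comes back at 6. Zinc-mediated Barbier propargylation of 4 with propargyl bromide (THF/aqueous NH4Cl) gives the racemic alcohol, that is 6 together with its (4R)-enantiomer F5. Kinetic resolution with Burkholderia cepacia lipase and vinyl acetate in MTBE should acetylate the R alcohol to the (4R)-acetate F6 and leave 6, which is separated by chromatography.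

**Further compounds**

F1 | step 8 | potassium (2Z,4S,6E)-1-[(4-methoxyphenyl)methoxy]-2,3,9-trimethyl-8-methylidenedeca-2,6-dien-4-olate | COc1ccc(COC/C(C)=C(C)\[C@@H]([O-])C/C=C/C(=C)C(C)C)cc1.[K+]
F2 | step 8 | potassium (1E,3S,4R)-4-ethenyl-3-{[(4-methoxyphenyl)methoxy]methyl}-2,3,6-trimethyl-5-methylidenehept-1-en-1-olate | COc1ccc(COC[C@](C)(/C(C)=C/[O-])[C@H](C=C)C(=C)C(C)C)cc1.[K+]
F3 | step 12 | [(1R,2R,6R)-2-ethenyl-1,6-dimethyl-3-(propan-2-ylidene)cyclohexyl]methyl trifluoromethanesulfonate | O=S(=O)(OC[C@]1(C)[C@H](C)CCC(=C(C)C)[C@H]1C=C)C(F)(F)F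
F4 | step 12 | caesium 6,8-dimethoxy-2-oxo-2H-chromen-7-olate | COc1cc2ccc(=O)oc2c(OC)c1[O-].[Cs+]
F5 | step 4 | (4R,5Z)-7-[(4-methoxyphenyl)methoxy]-5,6-dimethylhept-5-en-1-yn-4-ol | COc1ccc(COC/C(C)=C(C)\[C@H](O)CC#C)cc1
F6 | step 4 | (4R,5Z)-7-[(4-methoxyphenyl)methoxy]-5,6-dimethylhept-5-en-1-yn-4-yl acetate | COc1ccc(COC/C(C)=C(C)\[C@H](OC(C)=O)CC#C)cc1
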